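## Structural features

The target 35 is a tricyclic sesquiterpenoid triester built on a cyclobutane (C4–C5–C6–C7). C5 and C7 are spanned on one face by the bridge C10–C9–C8, which makes a bicyclo[3.1.1]heptanone with the ketone at C8, and C4 and C6 are tied on the other face by the chain C3–C2–C1–C11, which closes a seven-membered ring. Seven of the eight stereocentres form an unbroken row from C1 to C7, with C4 quaternary and the gem-dimethyl carbon C11 wedged between C1 and C6; the eighth, C10, sits next to C5 with its methyl on the side of C6 and away from the C4 methyl. The oxygens on C2 and C3 are cis to each other and trans to the oxygen on C1; the two neopentyl positions C1 and C3 carry angelates and C2 carries the acetate. The fragile parts are the angelates (Z-to-E isomerisation under nucleophiles, base or heat), the vicinal esters (acyl migration as soon as a neighbouring hydroxyl is free) and the strained cyclobutane next to a ketone. The real difficulty is the cyclobutane: four contiguous stereocentres, one of them quaternary, with every ring carbon shared with a six- or seven-membered ring. The key step exploits the fact that C5, C4, C7, C8, C9 and C10, with methyls on C4 and C10 and oxygen on C8, are the ring of 2,6-dimethylbenzoquinone: a cyclopropane C4–C6–C7 on that ring is one 1,2-shift of C6 (from C4 to C5) away from the cyclobutane, the C4 methyl makes the ring-expanded cation tertiary, and the chain C11–C1–C2–C3 hanging from C6 ends in an enol ether whose carbon C3 closes the seven-membered ring on C4.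

## Logic of the disconnections

35 ⇒ 34: the acetyl C–O bond on C2 is cut first. Acetyl migrates readily to a free neighbouring hydroxyl and angeloyl does not, so the acetate must be the last ester made, on an alcohol whose two neighbours are already acylated. The gain is that no intermediate holds an acetate beside a free hydroxyl. The forward step only has to acetylate a flanked secondary alcohol without disturbing the angelates.

34 ⇒ 33 ⇒ 32 + 26 ⇒ 31: the angeloyl C–O bond on C1 is cut, with the C2 oxygen parked as a triethylsilyl ether whose Si–O bond is cut on either side of the acylation. This leads back to the trans-1,2-diol 31, in which the C2 hydroxyl is the less hindered one, so the triester problem shrinks to a diol monoester. The forward steps must silylate C2 in preference to the neopentyl C1 hydroxyl and then esterify that neopentyl alcohol with 26 without Z/E isomerisation.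

31 ⇒ 30: the C2–H bond is cut (carbinol back to ketone). A C2 ketone beside a free C1 hydroxyl allows hydride delivery from that hydroxyl, which gives the trans C1/C2 relationship and removes one stereocentre from the problem. The reagent must reduce only a hydroxyl-bearing ketone, because C8 is also a ketone in 30.

30 ⇒ 29 ⇒ 28 ⇒ 27 ⇒ 24 + 26: the Si–O bond on C1, the C8–O double bond (back to the silyl-protected carbinol) and the angeloyl C–O bond on C3 are cut. The C3 ester is attached while C2 is still a ketone, so no acyl migration is possible, and C8 becomes a ketone only after the last enolisation towards C3; the ester and one carbonyl are thereby removed. The two silyl ethers (triethylsilyl on C8, tert-butyldimethylsilyl on C1) must come off one after the other.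

26 ⇒ 25: the anhydride C–O bond is cut. One activated angeloyl donor serves both angelate bonds, so the acid is activated once and away from the sensitive tricycle. The activation must proceed without a nucleophilic catalyst, so that the Z alkene of 25 is kept.

24 ⇒ 22: the C3–O bond is cut. The oxygen enters by oxidation of the C2 enolate, which can form only towards C3 on the kinetic side, leaving a ketone with one oxygenated stereocentre fewer. The oxygen must arrive anti to the silyloxy group on C1.

22 ⇒ 20: the key disconnection cuts C3–C4 and C5–C6 and restores C4–C6. The cyclobutane and the seven-membered ring vanish together, leaving a bicyclo[4.1.0]heptane with an open chain. Tracing the cascade backwards (retention at C4 and C6, inversion at C5) fixes 20: leaving group on C5 trans to the cyclopropane, C10 methyl cis to it, chain on C6 exo. C8 is carried as a silyl ether, because a ketal there would be opened by the silyl triflate and would place two donor oxygens where they can drive cleavage of C7–C8 from the C4 cation.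

20 ⇒ 18 ⇒ 17 ⇒ 16: the enol O–Si bond, the acetyl C–O bond on C5 and the C2–C3 bond (methyl Grignard reagent on the Weinreb amide of 16) are cut. Holding C2 as the amide protects it through the hydride and borane steps and takes the reactive enol ether and leaving group out of the earlier intermediates. The methyl ketone of 18 must be enolised in the presence of the acetate.

16 ⇒ 14 ⇒ 13 ⇒ 11: C5–O and C10–H are cut together (syn-hydroboration of the C5=C10 alkene of 14), and 14 is traced through 13 to 11, which removes two stereocentres at once. Reagents should approach C5 anti to the cyclopropane; a hydride would then leave the oxygen cis to the cyclopropane, whereas borane places the oxygen itself on the anti face and the hydrogen on C10 in the same event. The demand is facial selectivity of the kind shown by 2-carene.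

11 ⇒ 10 ⇒ 9: the O–Si and C8–H bonds are cut, back to the ene-dione 9 with no stereocentre on the six-membered ring apart from the ring fusion. The two carbonyls of 9 are told apart by hindrance: C8 is flanked by two CH groups, C5 by a quaternary carbon and a methylated alkene carbon. The forward reduction must therefore be a regioselective 1,2-reduction.

9 ⇒ 7 + 6: the cyclopropane bonds C6–C7 and C4–C6 are cut, which separates the carbocycle 6 from the chain 7 and makes the route convergent. The chain must end exo. C1 is too remote to choose the face, so the two facial diastereomers have to be separated at this point.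

7 ⇒ 5 ⇒ 4 ⇒ 3 ⇒ 2 ⇒ 1: the diazo group goes back to the aldehyde and alcohol, the amide C–N bond to the lactone C–O bond, the silyl ether to the alcohol. Compound 1 supplies C1 with its configuration, C2, C6 and C11 with both methyl groups, so no stereocentre of the chain has to be made. The forward steps must keep the C1 centre intact and must not let the opened lactone close again.

## Other disconnections considered

Alternative 1: The cut is C4–C7. Forward, lactone A1 (C8 carbonyl joined to the oxygen on C2, C3=C4 alkene in the cycloheptene) is enolised and O-silylated (lithium diisopropylamide, Me3SiCl) and rearranges by an Ireland–Claisen [3,3] shift across the ring to acid A2.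
- In its favour: a stereospecific pericyclic step that makes the quaternary C4 and the cyclobutane at once. It also leaves a C2=C3 alkene that could be dihydroxylated anti to the C1 oxygen to install both C2 and C3 oxygens in one step. On that point it is better than the chosen plan, which needs enolate oxidation and a directed reduction.
- Against it: the eight-membered lactone ring of A1 must contract to a strained cyclobutane through a boat-like transition state. The acid carbon C8 of A2 emerges on the alkene-bridge side of C7, trans to C10 across the cyclobutane, so C7 must be epimerised before C8–C9–C10 can be bridged. C9, the C10 methyl stereocentre and the whole six-membered ring remain to be built.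
- Comparison: on structure it forms one ring and one C–C bond against two and two. On mechanism it is the more predictable reaction, since the chosen key step has no direct precedent. On step economy it is worse because of the later annulation.

Alternative 2: The cut is C1–C2. Forward, iodo aldehyde A3 is treated with CrCl2 and catalytic NiCl2; the vinylchromium adds to the C1 aldehyde and closes the seven-membered ring as allylic alcohol A4.
- In its favour: a mild, chemoselective, well-established closure of medium rings onto hindered aldehydes; in reliability it is better than the chosen key step. A4 has the same useful C2=C3 alkene as A2.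
- Against it: it closes only the seven-membered ring. The bicyclo[3.1.1]heptane with its quaternary C4, a (Z)-iodovinyl group on that carbon and the neopentyl aldehyde chain on C6 must already exist in A3, so the real problem is untouched. C1 is created in the ring closure with uncertain control, whereas the chosen plan takes C1 from the chiral pool.
- Comparison: on structure it is the weaker (one bond, one ring, no cyclobutane). On mechanism it is the safer. Step economy depends entirely on a long route to A3.

Alternative 3: The cuts are C6–C11 and C3–C4. Forward, under (Me3Si)3SiH chain conditions the tertiary radical from bromo enone A6 adds to bridgehead C6 of bicyclobutane A5, the central C4–C6 bond breaks, and the C4 cyclobutyl radical closes on the vinyl terminus C3 to give ketone A7.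
- In its favour: the most convergent plan, with two C–C bonds and the seven-membered ring formed in one strain-driven step. A C4 radical has no bridging partner and can be captured on the concave face as easily as on the other; on that point it is better than the cationic capture of the chosen plan. In bonds formed it is its equal.
- Against it: A5 is an enantiopure, substituted, acid-labile tricyclo[4.1.0.0(2,7)]heptane that is hard to make. The first radical addition joins two neopentyl-type carbons. The C4 radical must prefer a 7-endo closure to hydrogen abstraction. A7 has no oxygen on C2 or C3 and no stereocentre at C1, so three oxygenated stereocentres (one at an unactivated carbon) remain.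
- Comparison: shorter before the key step, longer after it; the chosen plan arrives at its key product with C1 oxygenated and configured and C2 as a ketone.

Key step: step 14

Remark on the chemistry: carbons are numbered C1–C11 as in the ring of 35 (C1, C2, C3 the CH–O carbons, C4 the C–Me, C4–C5–C6–C7 the cyclobutane, C8 the ketone, C9 CH2, C10 CH–Me, C11 CMe2). For the bicyclo[4.1.0]heptanes 9–20, β is the face of the six-membered ring that carries C6 and α the opposite face. The cycloaddition of step 5 is assumed to show no useful facial preference from the remote C1 centre, so 9 is taken on after separation from its facial diastereomer. The mixed anhydride 26 is assumed to keep as a cold toluene solution under argon for the interval between its two uses.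

## Route

Step 1
Reactants: 1 (S)-pantolactone
Product: 2 (S)-O-(tert-butyldimethylsilyl)pantolactone
Conditions: t-BuMe2SiCl, imidazole, DMF, rt
Reagents that add atoms: tert-butyldimethylsilyl chloride, CC(C)(C)[Si](C)(C)Cl
Why: Standard silylation of a hindered secondary alcohol; the C1 stereocentre is untouched, and a bulky silyl ether is wanted later to keep this oxygen from attacking the cation.

Step 2
Reactants: 2 (S)-O-(tert-butyldimethylsilyl)pantolactone
Product: 3 (S)-2-(tert-butyldimethylsilyloxy)-4-hydroxy-N-methoxy-N,3,3-trimethylbutanamide
Conditions: MeNH(OMe)·HCl, Me3Al, CH2Cl2, 0 °C → rt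
Reagents that add atoms: N,O-dimethylhydroxylamine hydrochloride, CNOC.Cl
Why: Weinreb aminolysis of a lactone with the aluminium amide frees the C6 alcohol and masks C2 as an amide that tolerates the later hydride, borane and diazo chemistry; the product is oxidised at once to forestall relactonisation.

Step 3
Reactants: 3 (S)-2-(tert-butyldimethylsilyloxy)-4-hydroxy-N-methoxy-N,3,3-trimethylbutanamide
Product: 4 (S)-2-(tert-butyldimethylsilyloxy)-N-methoxy-N,3,3-trimethyl-4-oxobutanamide
Conditions: Dess–Martin periodinane, NaHCO3, CH2Cl2, 0 °C → rt
Reagents that add atoms: none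
Why: Dess–Martin oxidation of a primary neopentyl alcohol; the aldehyde has no α-hydrogen and cannot enolise or eliminate.

Step 4
Reactants: 4 (S)-2-(tert-butyldimethylsilyloxy)-N-methoxy-N,3,3-trimethyl-4-oxobutanamide
Product: 5 (S,E)-2-(tert-butyldimethylsilyloxy)-4-hydrazinylidene-N-methoxy-N,3,3-trimethylbutanamide
Conditions: N2H4·H2O (excess), EtOH, 0 °C → rt; used at once
Reagents that add atoms: hydrazine hydrate, NN.O
Why: Hydrazone formation from an aldehyde; excess hydrazine and the α-quaternary centre suppress azine formation, and the amide is far less electrophilic than the aldehyde.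

Step 5
Reactants: 5 (S,E)-2-(tert-butyldimethylsilyloxy)-4-hydrazinylidene-N-methoxy-N,3,3-trimethylbutanamide; 6 2,6-dimethyl-1,4-benzoquinone
Product: 9 bicyclo[4.1.0]hept-3-ene-2,5-dione (cyclopropane C4–C6–C7; ketones C5 and C8; C9=C10; amide chain exo on C6; 1S,4S,6S,7R in the numbering used here), via diazoalkane 7 (not isolated), via 1-pyrazoline 8 (not isolated)
Conditions: MnO2, CH2Cl2, 0 °C; filter; 6 (1.5 equiv), −20 °C → rt; then PhMe, 80 °C
Reagents that add atoms: none
Why: Hydrazone oxidation gives a non-stabilised diazoalkane that has no β-hydrogen; it should add as a 1,3-dipole to the quinone with its carbon on the unsubstituted carbon C7 and nitrogen on C4, and the pyrazoline loses N2 to the homoquinone (the classical diazoalkane–quinone route), the bulky chain ending exo; the remote C1 centre gives no facial control, so 9 is separated by chromatography from the diastereomer with the mirror-image bicycle.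

Step 6
Reactants: 9 bicyclo[4.1.0]hept-3-ene-2,5-dione (amide chain exo on C6)
Product: 10 8β-hydroxy enone (C8–OH cis to the cyclopropane; C5 ketone; C9=C10)
Conditions: NaBH4, CeCl3·7H2O, MeOH, −78 °C
Reagents that add atoms: none
Why: Luche 1,2-reduction should select the C8 carbonyl (flanked by two CH groups) over C5 (flanked by a quaternary carbon and a methylated alkene carbon); hydride arrives anti to the cyclopropane, whose endo hydrogen screens the β face, and the new centre is only temporary.

Step 7
Reactants: 10 8β-hydroxy enone
Product: 11 8β-triethylsilyloxy enone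
Conditions: Et3SiCl, imidazole, DMF, 0 °C
Reagents that add atoms: chlorotriethylsilane, CC[Si](CC)(CC)Cl
Why: Silylation under basic conditions protects an allylic, cyclopropylcarbinyl alcohol without ionising it; a silyl ether (not an ester or ketal) is chosen because it is no leaving group towards Me3SiOTf and is cleaved later before the tert-butyldimethylsilyl ether.

Step 8
Reactants: 11 8β-triethylsilyloxy enone
Product: 13 C5 enol triflate (C5=C10 alkene; C9 now CH2), via lithium enolate 12 (not isolated)
Conditions: LiBH(s-Bu)3, THF, −78 °C; then N-(5-chloro-2-pyridyl)bis(trifluoromethanesulfonimide), −78 → 0 °C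
Reagents that add atoms: N-(5-chloro-2-pyridyl)bis(trifluoromethanesulfonimide), FC(F)(F)S(=O)(=O)N(c1ccc(Cl)cn1)S(=O)(=O)C(F)(F)F
Why: Conjugate hydride addition to the unsubstituted β-carbon C9 gives the regiodefined C5 enolate, which is trapped on oxygen (reductive triflation); the amide is inert at −78 °C and no stereocentre is formed.

Step 9
Reactants: 13 C5 enol triflate
Product: 14 bicyclo[4.1.0]hept-2-ene with C5=C10 (C5–H; methyl on C10; 8β-silyl ether)
Conditions: Pd(OAc)2 (cat.), PPh3, Bu3N, HCO2H, DMF, 60 °C
Reagents that add atoms: none
Why: Palladium-catalysed formate reduction of a vinyl triflate replaces OTf by H with the alkene position fixed; the cyclopropane carries no activating group and should survive.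

Step 10
Reactants: 14 bicyclo[4.1.0]hept-2-ene with C5=C10
Product: 16 5α-alcohol (C5–OH trans to the cyclopropane; C10 methyl β and cis to it), via alkylborane 15 (not isolated)
Conditions: BH3·SMe2, THF, 0 °C → rt; then NaOH, H2O2, 0 °C
Reagents that add atoms: hydrogen peroxide, OO
Why: Hydroboration–oxidation places boron on the less substituted C5 and hydrogen on C10 in a syn addition from the face anti to the cyclopropane (reinforced by the β silyl ether on C8), as in the hydroboration of 2-carene; this sets C5 and C10 together, and the amide is reduced only slowly by borane at 0 °C.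

Step 11
Reactants: 16 5α-alcohol with Weinreb amide
Product: 17 methyl ketone (C3 methyl on the C2 carbonyl; C5–OH free)
Conditions: MeMgBr (3.5 equiv), THF, 0 °C; aq. NH4Cl
Reagents that add atoms: methylmagnesium bromide, C[Mg]Br
Why: Grignard addition to a Weinreb amide stops at the chelated tetrahedral adduct and gives the ketone on work-up; the C5 alkoxide merely consumes one equivalent.

Step 12
Reactants: 17 methyl ketone with free C5–OH
Product: 18 C5 acetate (5α)
Conditions: Ac2O, DMAP, Et3N, CH2Cl2, rt
Reagents that add atoms: acetic anhydride, CC(=O)OC(C)=O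
Why: DMAP-catalysed acetylation of a hindered secondary alcohol installs the leaving group trans to the cyclopropane.

Step 13
Reactants: 18 C5 acetate
Product: 20 key precursor (C2 tert-butyldimethylsilyl enol ether C2=C3; C1 silyl ether; 5α-acetate; 8β-triethylsilyl ether), via lithium enolate 19 (not isolated)
Conditions: LiN(SiMe3)2, THF, −78 °C; t-BuMe2SiCl, HMPA, −78 → 0 °C
Reagents that add atoms: tert-butyldimethylsilyl chloride, CC(C)(C)[Si](C)(C)Cl
Why: Kinetic enolisation of the methyl ketone at the methyl group (the other α-position is a hindered silyloxy methine) with an amide base too weak to enolise the acetate appreciably, then O-silylation; the tert-butyldimethylsilyl enol ether is robust enough to isolate.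

Step 14
Reactants: 20 key precursor (bicyclo[4.1.0]heptane C5 acetate with the C2 silyl enol ether chain on C6)
Product: 22 tricyclic C2 ketone (cyclobutane C4–C5–C6–C7; seven-membered ring closed by C3–C4; C1 tert-butyldimethylsilyl ether; C8 triethylsilyl ether), via tertiary cation 21 (not isolated)
Conditions: Me3SiOTf (1.2 equiv), 2,6-di-tert-butyl-4-methylpyridine, CH2Cl2 (0.005 M), −78 → −40 °C; aq. NaHCO3
Reagents that add atoms: none
Why: Proposed new method: Me3SiOTf silylates the acetate carbonyl and the C5–O bond ionises with help from the cyclopropane bond C4–C6, which lies anti to the leaving group in the conformer with the acetate axial; C6 moves from C4 to C5 with inversion at C5 and retention at C6, turning the bicyclo[4.1.0]heptyl cation into the tertiary 6-methylbicyclo[3.1.1]hept-6-yl cation 21, whose charge rests on methyl-bearing C4. The closest known chemistry is the solvolytic interconversion of bicyclo[4.1.0]hept-2-yl and bicyclo[3.1.1]hept-6-yl cations with external nucleophiles and the Lewis-acid alkylation of silyl enol ethers by tertiary cations; joining the two in one intramolecular event is without precedent. The cyclobutane C4–C5–C6–C7 closes by this 1,2-alkyl shift (cyclopropylcarbinyl-to-cyclobutyl ring expansion), and the seven-membered ring closes when the enol ether terminus C3 attacks C4, a closure that is 7-endo with respect to the enol ether, after which the oxocarbenium ion gives up its silyl group to triflate and leaves the C2 ketone. C5 is set by the backside migration of C6; C4 is set by the tether, because C3 hangs from C6 through C2–C1–C11 and can reach only the lobe of the C4 cation inside the fold of the cyclobutane, the face C6 has left, so that the methyl ends syn to the C8–C9–C10 bridge. The step needs capture at C4 rather than at C5 (which would make a trans-fused cyclopropane), at the bridging carbon C6 (a five-membered closure with cleavage of a ring bond to a cyclohexene) or loss of a methyl proton; the tertiary methyl-stabilised charge at C4, the neopentyl screening of C6 and a cold, non-basic, non-nucleophilic medium are expected to secure this. The bulky silyl ether keeps the C1 oxygen from competing, and C8 is a silyl ether because a ketal would be ionised by the silyl triflate and would promote Grob-type cleavage of C7–C8 from the C4 cation. High dilution suppresses intermolecular alkylation.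

Step 15
Reactants: 22 tricyclic C2 ketone
Product: 24 C3 alcohol (α-hydroxy ketone; C3–OH trans to the C1 silyloxy group), via potassium enolate 23 (not isolated)
Conditions: KN(SiMe3)2, THF, −78 °C; 2-(phenylsulfonyl)-3-phenyloxaziridine, −78 °C; aq. NH4Cl
Reagents that add atoms: 2-(phenylsulfonyl)-3-phenyloxaziridine, O=S(=O)(N1OC1c1ccccc1)c1ccccc1
Why: Davis oxidation of the kinetic enolate, which forms towards the C3 methylene and not the silyloxy methine C1; the C1 silyloxy group, pushed pseudo-axial by allylic strain with the enolate oxygen, should screen its own face so that oxygen arrives trans to it.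

Step 16
Reactants: 25 angelic acid
Product: 26 angelic 2,4,6-trichlorobenzoic anhydride (toluene stock solution)
Conditions: 2,4,6-Cl3C6H2COCl, Et3N, PhMe, 0 °C → rt; filtered under argon; kept as a PhMe solution at −20 °C
Reagents that add atoms: 2,4,6-trichlorobenzoyl chloride, O=C(Cl)c1c(Cl)cc(Cl)cc1Cl
Why: Acylation of the triethylammonium carboxylate by the hindered acid chloride gives the Yamaguchi mixed anhydride; no nucleophilic catalyst is present, so the (Z)-alkene should not isomerise, and one batch, freed from the ammonium salt by filtration, supplies both angeloylations.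

Step 17
Reactants: 24 C3 alcohol; 26 angelic 2,4,6-trichlorobenzoic anhydride
Product: 27 C3 angelate (C2 ketone; C1 and C8 silyl ethers)
Conditions: 26 (3 equiv), Et3N, PhMe, 75 °C
Reagents that add atoms: none
Why: Yamaguchi esterification: the alcohol attacks the unhindered angeloyl carbonyl of the mixed anhydride, and the absence of a nucleophilic catalyst is the established way to angeloylate hindered secondary alcohols without Z-to-E isomerisation; with C2 still a ketone no acyl migration is possible.

Step 18
Reactants: 27 C3 angelate with C8 triethylsilyl ether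
Product: 28 C8 alcohol (C1 tert-butyldimethylsilyl ether retained)
Conditions: PPTS, MeOH/CH2Cl2, 0 °C
Reagents that add atoms: none
Why: Mild acidic methanolysis cleaves a secondary triethylsilyl ether far faster than a hindered tert-butyldimethylsilyl ether; no further enolisation is planned, so C8 can be unmasked at this stage.

Step 19
Reactants: 28 C8 alcohol
Product: 29 C2,C8 diketone (C3 angelate; C1 silyl ether)
Conditions: Dess–Martin periodinane, NaHCO3, CH2Cl2, rt
Reagents that add atoms: none
Why: Dess–Martin oxidation of the only free hydroxyl under buffered, non-epimerising conditions installs the C8 ketone of the target.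

Step 20
Reactants: 29 C2,C8 diketone with C1 silyl ether
Product: 30 C1 alcohol (α-hydroxy ketone at C1/C2)
Conditions: HF·pyridine, pyridine, THF, rt
Reagents that add atoms: none
Why: Buffered acidic fluoride removes the hindered silyl ether without base, so neither the angelate nor the α-stereocentres are disturbed.

Step 21
Reactants: 30 C1 alcohol
Product: 31 C1,C2 trans-diol (C2–OH cis to the C3 angelate; C8 ketone intact)
Conditions: Me4NBH(OAc)3, AcOH/MeCN, −20 °C
Reagents that add atoms: none
Why: Hydroxyl-directed (Saksena–Evans) reduction: the C1 hydroxyl binds the borohydride and delivers hydride to its own face of the C2 ketone, giving the trans-diol; the reagent does not reduce ketones that lack a neighbouring hydroxyl, so C8 and the angelate are spared.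

Step 22
Reactants: 31 C1,C2 trans-diol
Product: 32 C2 triethylsilyl ether (C1–OH free)
Conditions: Et3SiCl (1.1 equiv), imidazole, DMF, −20 °C
Reagents that add atoms: chlorotriethylsilane, CC[Si](CC)(CC)Cl
Why: Selective silylation of the less hindered C2 hydroxyl over the neopentyl C1 hydroxyl; parking C2 as a silyl ether keeps an acetyl group out of the molecule until the last step.

Step 23
Reactants: 32 C2 triethylsilyl ether with free C1–OH; 26 angelic 2,4,6-trichlorobenzoic anhydride
Product: 33 C1,C3 bis-angelate (C2 triethylsilyl ether)
Conditions: 26 (5 equiv), Et3N, PhMe, 80 °C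
Reagents that add atoms: none
Why: The same Yamaguchi angeloylation with the stock mixed anhydride, applied to the neopentyl C1 alcohol; the amine conditions do not enolise the C8 ketone or move the silyl group, and no migratable acyl group is present.

Step 24
Reactants: 33 C1,C3 bis-angelate
Product: 34 C2 alcohol flanked by the two angelates
Conditions: HF·pyridine, pyridine, THF, 0 °C
Reagents that add atoms: none
Why: Acidic fluoride cleavage of the triethylsilyl ether; the hindered, conjugated angeloyl groups migrate very slowly under these non-basic conditions.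

Step 25
Reactants: 34 C2 alcohol
Product: 35 target CNP0197834.1
Conditions: Ac2O, DMAP (cat.), pyridine, CH2Cl2, rt
Reagents that add atoms: acetic anhydride, CC(=O)OC(C)=O
Why: Fast acetylation of the last free hydroxyl as the final step, so that the acetate never faces a free neighbouring alcohol; brief exposure to catalytic DMAP at room temperature should leave the angelates unisomerised.

## Compound list

1 | (S)-pantolactone | CC1(C)COC(=O)[C@H]1O | starting material
2 | (S)-O-(tert-butyldimethylsilyl)pantolactone | CC1(C)COC(=O)[C@H]1O[Si](C)(C)C(C)(C)C | intermediate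
3 | (S)-2-(tert-butyldimethylsilyloxy)-4-hydroxy-N-methoxy-N,3,3-trimethylbutanamide | CON(C)C(=O)[C@@H](O[Si](C)(C)C(C)(C)C)C(C)(C)CO | intermediate
4 | (S)-2-(tert-butyldimethylsilyloxy)-N-methoxy-N,3,3-trimethyl-4-oxobutanamide | CON(C)C(=O)[C@@H](O[Si](C)(C)C(C)(C)C)C(C)(C)C=O | intermediate
5 | (S,E)-hydrazone of 4 | CON(C)C(=O)[C@@H](O[Si](C)(C)C(C)(C)C)C(C)(C)/C=N/N | intermediate
6 | 2,6-dimethyl-1,4-benzoquinone | CC1=CC(=O)C=C(C)C1=O | starting material
7 | (S)-2-(tert-butyldimethylsilyloxy)-4-diazo-N-methoxy-N,3,3-trimethylbutanamide | CON(C)C(=O)[C@@H](O[Si](C)(C)C(C)(C)C)C(C)(C)C=[N+]=[N-] | intermediate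
8 | cis-fused 1-pyrazoline (C6 on C7, N on C4) | CON(C)C(=O)[C@@H](O[Si](C)(C)C(C)(C)C)C(C)(C)[C@H]1N=N[C@@]2(C)[C@@H]1C(=O)C=C(C)C2=O | intermediate
9 | bicyclo[4.1.0]hept-3-ene-2,5-dione, amide chain exo on C6 (1S,4S,6S,7R) | CON(C)C(=O)[C@@H](O[Si](C)(C)C(C)(C)C)C(C)(C)[C@H]1[C@@]2(C)[C@@H]1C(=O)C=C(C)C2=O | intermediate
10 | 8β-hydroxy enone | CON(C)C(=O)[C@@H](O[Si](C)(C)C(C)(C)C)C(C)(C)[C@H]1[C@@]2(C)[C@@H]1[C@@H](O)C=C(C)C2=O | intermediate
11 | 8β-triethylsilyloxy enone | CON(C)C(=O)[C@@H](O[Si](C)(C)C(C)(C)C)C(C)(C)[C@H]1[C@@]2(C)[C@@H]1[C@@H](O[Si](CC)(CC)CC)C=C(C)C2=O | intermediate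
12 | lithium C5 enolate | CON(C)C(=O)[C@@H](O[Si](C)(C)C(C)(C)C)C(C)(C)[C@H]1[C@@]2(C)[C@@H]1[C@@H](O[Si](CC)(CC)CC)CC(C)=C2[O-].[Li+] | intermediate
13 | C5 enol triflate | CON(C)C(=O)[C@@H](O[Si](C)(C)C(C)(C)C)C(C)(C)[C@H]1[C@@]2(C)[C@@H]1[C@@H](O[Si](CC)(CC)CC)CC(C)=C2OS(=O)(=O)C(F)(F)F | intermediate
14 | C5=C10 alkene (vinylcyclopropane) | CON(C)C(=O)[C@@H](O[Si](C)(C)C(C)(C)C)C(C)(C)[C@H]1[C@@]2(C)[C@@H]1[C@@H](O[Si](CC)(CC)CC)CC(C)=C2 | intermediate
15 | C5 alkylborane | CON(C)C(=O)[C@@H](O[Si](C)(C)C(C)(C)C)C(C)(C)[C@H]1[C@@]2(C)[C@@H]1[C@@H](O[Si](CC)(CC)CC)C[C@@H](C)[C@@H]2B | intermediate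
16 | 5α-alcohol, C10 methyl β | CON(C)C(=O)[C@@H](O[Si](C)(C)C(C)(C)C)C(C)(C)[C@H]1[C@@]2(C)[C@@H]1[C@@H](O[Si](CC)(CC)CC)C[C@@H](C)[C@@H]2O | intermediate
17 | methyl ketone, C5–OH free | CC(=O)[C@@H](O[Si](C)(C)C(C)(C)C)C(C)(C)[C@H]1[C@@]2(C)[C@@H]1[C@@H](O[Si](CC)(CC)CC)C[C@@H](C)[C@@H]2O | intermediate
18 | methyl ketone 5α-acetate | CC(=O)[C@@H](O[Si](C)(C)C(C)(C)C)C(C)(C)[C@H]1[C@@]2(C)[C@@H]1[C@@H](O[Si](CC)(CC)CC)C[C@@H](C)[C@@H]2OC(C)=O | intermediate
19 | lithium enolate of 18 | [Li+].C=C([O-])[C@@H](O[Si](C)(C)C(C)(C)C)C(C)(C)[C@H]1[C@@]2(C)[C@@H]1[C@@H](O[Si](CC)(CC)CC)C[C@@H](C)[C@@H]2OC(C)=O | intermediate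
20 | key precursor: bicyclo[4.1.0]heptane 5α-acetate with C2 silyl enol ether chain on C6 | C=C(O[Si](C)(C)C(C)(C)C)[C@@H](O[Si](C)(C)C(C)(C)C)C(C)(C)[C@H]1[C@@]2(C)[C@@H]1[C@@H](O[Si](CC)(CC)CC)C[C@@H](C)[C@@H]2OC(C)=O | intermediate
21 | tertiary bicyclo[3.1.1]hept-6-yl cation (charge on C4), triflate | C=C(O[Si](C)(C)C(C)(C)C)[C@@H](O[Si](C)(C)C(C)(C)C)C(C)(C)[C@H]1[C@H]2[C+](C)[C@@H]1[C@@H](O[Si](CC)(CC)CC)C[C@H]2C.[O-]S(=O)(=O)C(F)(F)F | intermediate
22 | tricyclic C2 ketone, C1 and C8 silyl ethers | CC(C)(C)[Si](C)(C)O[C@@H]1C(=O)C[C@]2(C)[C@@H]3[C@@H]([C@H]2[C@@H](O[Si](CC)(CC)CC)C[C@H]3C)C1(C)C | intermediate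
23 | potassium enolate of 22 | CC(C)(C)[Si](C)(C)O[C@@H]1C([O-])=C[C@]2(C)[C@@H]3[C@@H]([C@H]2[C@@H](O[Si](CC)(CC)CC)C[C@H]3C)C1(C)C.[K+] | intermediate
24 | C3 alcohol (α-hydroxy ketone) | CC(C)(C)[Si](C)(C)O[C@@H]1C(=O)[C@@H](O)[C@]2(C)[C@@H]3[C@@H]([C@H]2[C@@H](O[Si](CC)(CC)CC)C[C@H]3C)C1(C)C | intermediate
25 | angelic acid | C/C=C(/C)C(=O)O | starting material
26 | angelic 2,4,6-trichlorobenzoic anhydride | C/C=C(/C)C(=O)OC(=O)c1c(Cl)cc(Cl)cc1Cl | intermediate
27 | C3 angelate | CC(C)(C)[Si](C)(C)O[C@@H]1C(=O)[C@@H](OC(=O)/C(C)=C\C)[C@]2(C)[C@@H]3[C@@H]([C@H]2[C@@H](O[Si](CC)(CC)CC)C[C@H]3C)C1(C)C | intermediate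
28 | C8 alcohol | CC(C)(C)[Si](C)(C)O[C@@H]1C(=O)[C@@H](OC(=O)/C(C)=C\C)[C@]2(C)[C@@H]3[C@@H]([C@H]2[C@@H](O)C[C@H]3C)C1(C)C | intermediate
29 | C2,C8 diketone | CC(C)(C)[Si](C)(C)O[C@@H]1C(=O)[C@@H](OC(=O)/C(C)=C\C)[C@]2(C)[C@@H]3[C@@H]([C@H]2C(=O)C[C@H]3C)C1(C)C | intermediate
30 | C1 alcohol | O[C@@H]1C(=O)[C@@H](OC(=O)/C(C)=C\C)[C@]2(C)[C@@H]3[C@@H]([C@H]2C(=O)C[C@H]3C)C1(C)C | intermediate
31 | C1,C2 trans-diol | O[C@@H]1[C@@H](O)[C@@H](OC(=O)/C(C)=C\C)[C@]2(C)[C@@H]3[C@@H]([C@H]2C(=O)C[C@H]3C)C1(C)C | intermediate
32 | C2 triethylsilyl ether | O[C@@H]1[C@@H](O[Si](CC)(CC)CC)[C@@H](OC(=O)/C(C)=C\C)[C@]2(C)[C@@H]3[C@@H]([C@H]2C(=O)C[C@H]3C)C1(C)C | intermediate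
33 | C1,C3 bis-angelate, C2 triethylsilyl ether | C/C=C(/C)C(=O)O[C@@H]1[C@@H](O[Si](CC)(CC)CC)[C@@H](OC(=O)/C(C)=C\C)[C@]2(C)[C@@H]3[C@@H]([C@H]2C(=O)C[C@H]3C)C1(C)C | intermediate
34 | C2 alcohol | C/C=C(/C)C(=O)O[C@@H]1[C@@H](O)[C@@H](OC(=O)/C(C)=C\C)[C@]2(C)[C@@H]3[C@@H]([C@H]2C(=O)C[C@H]3C)C1(C)C | intermediate
35 | CNP0197834.1 | C/C=C(/C)C(=O)O[C@@H]1[C@@H](OC(C)=O)[C@@H](OC(=O)/C(C)=C\C)[C@]2(C)[C@@H]3[C@@H]([C@H]2C(=O)C[C@H]3C)C1(C)C | target

## Step count and least certain steps

Total step count: 25. Longest linear sequence: 24 steps (1 to 35 through steps 1–15 and 17–25). Step 16 makes 26 from 25 on a one-step side branch; 6 enters at step 5 and 26 at steps 17 and 23.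

Step 14 (key step). The most likely failure is capture of the delocalised cation at the wrong site: a five-membered closure of C3 onto the bridging carbon C6 with cleavage of a ring bond, or loss of a methyl proton before the seven-membered ring closes. The reason is that closure at C4 must use the cation lobe inside the fold of the cyclobutane, the side of its cross-ring interaction with C6, whereas nucleophiles normally take the outer lobe. The fallback replaces cationic by radical capture, uses known reactions, sets out from 18 and returns at 22. Buffered solvolysis of 18 (aqueous hexafluoroisopropanol, 2,6-lutidine, 40 °C), the known cyclopropylcarbinyl-to-cyclobutyl expansion with capture by water, would give the tertiary 6-methylbicyclo[3.1.1]heptan-6-ol F1. Dehydration with the Burgess reagent can run only towards the methyl group, since C5 and C7 are bridgeheads, and gives the methylenecyclobutane F2. KN(SiMe3)2 and PhNTf2 turn the methyl ketone into the enol triflate F3, and PhSO2Na with Pd2(dba)3 and Xantphos gives the vinyl sulfone F4. Fe(acac)3 and PhSiH3 in EtOH add a hydrogen atom to the exocyclic methylene, and the tertiary C4 radical, which has no facial constraint, closes on C3 of the vinyl sulfone (7-endo Giese addition) to the tricyclic C2 sulfone F5. Deprotonation with n-BuLi and oxidation with Me3SiOOSiMe3 (oxidative desulfonylation) return 22.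

Step 5. The most likely failures are loss of the non-stabilised diazoalkane 7 (azine formation, or nitrogen loss with methyl shift) before it meets the quinone, and hydrogen migration during extrusion from 8, which would give an alkylated quinone instead of the cyclopropane. In addition, no facial discrimination is expected from C1. The fallback sets out from 4 and returns at 9. Aldehyde 4 is condensed with TsNHNH2 to the tosylhydrazone F6. Its sodium salt (NaH) releases 7 slowly under phase transfer (BnEt3NCl, dioxane, 40 °C) in the presence of 6, so that 7 never accumulates (Bamford–Stevens generation). Pyrazoline 8 is then photolysed (350 nm, 0 °C) rather than heated.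

Step 10. The most likely failure is addition of borane from the cyclopropane face, because the C4 methyl screens the other face of C5; this would give the C5/C10 bis-epimer. The fallback sets out from 11 and returns at 16. Hydrogenation of 11 (H2, Pd/C, EtOAc) anti to the C8 silyl ether gives the saturated ketone F7 with the C10 methyl cis to the cyclopropane. Hydride reduction (NaBH4, MeOH) from the cyclopropane face then gives 16. The two methods are complementary: borane leaves the oxygen on the face it attacks, a hydride leaves it on the opposite face, so whichever face C5 offers, one of them leads to 16.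

Step 15. The most likely failure is poor facial selectivity of oxygen transfer, if the C1 silyloxy group sits pseudo-equatorial and screens neither face of the enolate. The fallback sets out from 22 and returns at 24. KN(SiMe3)2 and PhNTf2 give the enol triflate F8; Pd(OAc)2, PPh3, Bu3N and HCO2H reduce it to the cycloheptene F9. OsO4 with N-methylmorpholine N-oxide dihydroxylates the alkene anti to the allylic silyloxy group to the cis-diol F10. Oxidation of the less hindered C2 carbinol (Dess–Martin periodinane, 1 equiv; C3 is neopentyl) then gives 24.

Step 23. The most likely failures are incomplete acylation of the neopentyl C1 hydroxyl beside the C2 silyl ether and Z-to-E isomerisation of the angeloyl group under forcing conditions. The fallback sets out from 32 and returns at 33. The C1 hydroxyl is esterified with 2-[bis(2,2,2-trifluoroethoxy)phosphoryl]propanoic acid (DCC, DMAP) to the phosphonate ester F11. A Still–Gennari olefination (KN(SiMe3)2, 18-crown-6, THF, −78 °C; MeCHO) then builds the (Z)-2-methylbut-2-enoate directly on the oxygen; the phosphonate is far more acidic than the C8 ketone.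

## Further compounds

F1 | step 14 | tertiary 6-methylbicyclo[3.1.1]heptan-6-ol (C4–OH) with methyl ketone chain on C6 | CC(=O)[C@@H](O[Si](C)(C)C(C)(C)C)C(C)(C)[C@H]1[C@H]2[C@](C)(O)[C@@H]1[C@@H](O[Si](CC)(CC)CC)C[C@H]2C
F2 | step 14 | methylenecyclobutane (C4 exocyclic methylene) | CC(=O)[C@@H](O[Si](C)(C)C(C)(C)C)C(C)(C)[C@H]1[C@H]2C(=C)[C@@H]1[C@@H](O[Si](CC)(CC)CC)C[C@H]2C
F3 | step 14 | C2 enol triflate of F2 | C=C(OS(=O)(=O)C(F)(F)F)[C@@H](O[Si](C)(C)C(C)(C)C)C(C)(C)[C@H]1[C@H]2C(=C)[C@@H]1[C@@H](O[Si](CC)(CC)CC)C[C@H]2C
F4 | step 14 | C2 vinyl phenyl sulfone | C=C(S(=O)(=O)c1ccccc1)[C@@H](O[Si](C)(C)C(C)(C)C)C(C)(C)[C@H]1[C@H]2C(=C)[C@@H]1[C@@H](O[Si](CC)(CC)CC)C[C@H]2C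
F5 | step 14 | tricyclic C2 phenyl sulfone (C2 epimers) | CC(C)(C)[Si](C)(C)O[C@@H]1C(S(=O)(=O)c4ccccc4)C[C@]2(C)[C@@H]3[C@@H]([C@H]2[C@@H](O[Si](CC)(CC)CC)C[C@H]3C)C1(C)C
F6 | step 5 | (S,E)-tosylhydrazone of 4 | CON(C)C(=O)[C@@H](O[Si](C)(C)C(C)(C)C)C(C)(C)/C=N/NS(=O)(=O)c1ccc(C)cc1
F7 | step 10 | saturated C5 ketone, C10 methyl β | CON(C)C(=O)[C@@H](O[Si](C)(C)C(C)(C)C)C(C)(C)[C@H]1[C@@]2(C)[C@@H]1[C@@H](O[Si](CC)(CC)CC)C[C@@H](C)C2=O
F8 | step 15 | tricyclic C2 enol triflate (C2=C3) | CC(C)(C)[Si](C)(C)O[C@@H]1C(OS(=O)(=O)C(F)(F)F)=C[C@]2(C)[C@@H]3[C@@H]([C@H]2[C@@H](O[Si](CC)(CC)CC)C[C@H]3C)C1(C)C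
F9 | step 15 | tricyclic C2=C3 alkene | CC(C)(C)[Si](C)(C)O[C@@H]1C=C[C@]2(C)[C@@H]3[C@@H]([C@H]2[C@@H](O[Si](CC)(CC)CC)C[C@H]3C)C1(C)C
F10 | step 15 | C2,C3 cis-diol trans to the C1 silyl ether | CC(C)(C)[Si](C)(C)O[C@@H]1[C@@H](O)[C@@H](O)[C@]2(C)[C@@H]3[C@@H]([C@H]2[C@@H](O[Si](CC)(CC)CC)C[C@H]3C)C1(C)C
F11 | step 23 | C1 2-[bis(2,2,2-trifluoroethoxy)phosphoryl]propanoate | CC(C(=O)O[C@@H]1[C@@H](O[Si](CC)(CC)CC)[C@@H](OC(=O)/C(C)=C\C)[C@]2(C)[C@@H]3[C@@H]([C@H]2C(=O)C[C@H]3C)C1(C)C)P(=O)(OCC(F)(F)F)OCC(F)(F)F
A1 | alternative 1 | bridged cycloheptene lactone (C8 carbonyl on the C2 oxygen, C3=C4) | COc1ccc(CO[C@@H]2[C@@H]3C=C(C)[C@@H](CO[Si](C)(C)C(C)(C)C)[C@@H](CC(=O)O3)C2(C)C)cc1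
A2 | alternative 1 | bicyclo[4.1.1]oct-2-ene C8 acid | COc1ccc(CO[C@@H]2C=C[C@]3(C)[C@@H](CO[Si](C)(C)C(C)(C)C)[C@@H]([C@@H]3C(=O)O)C2(C)C)cc1
A3 | alternative 2 | bicyclo[3.1.1]heptane with (Z)-iodovinyl on C4 and C1 aldehyde chain on C6 | I/C=C\[C@]1(C)[C@@H]2[C@@H]([C@H]1C3(OCCO3)C[C@H]2C)C(C)(C)C=O
A4 | alternative 2 | tricyclic C1 allylic alcohol | O[C@@H]1C=C[C@]2(C)[C@@H]3[C@@H]([C@H]2C4(OCCO4)C[C@H]3C)C1(C)C
A5 | alternative 3 | methyl-substituted tricyclo[4.1.0.0(2,7)]heptane ketal (bicyclobutane, central bond C4–C6) | C[C@]12[C@@H]3[C@H]1[C@H]2C4(OCCO4)C[C@H]3C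
A6 | alternative 3 | 4-bromo-4-methylpent-1-en-3-one | CC(C)(Br)C(=O)C=C
A7 | alternative 3 | tricyclic C1 ketone with C8 ketal | O=C1CC[C@]2(C)[C@@H]3[C@@H]([C@H]2C4(OCCO4)C[C@H]3C)C1(C)C
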